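**Plan**

- Retrosynthesis, first cut: in the furanone ring (O1, C2, C3, C4, C5) the bonds C2–C3 and O1–C5 are cut. This removes C2 and O1 as CO2 and leaves C3–C4–C5 as an allyl triad whose central carbon C4 carries the dienyl chain. A phenylsulfonyl group on this triad makes one end nucleophilic (α-sulfonyl carbanion) and then leaves as sulfinate, so the other end becomes electrophilic (allyl–palladium). The chain, attached at the central carbon, is cross-conjugated and stays out of the event.
- Further cuts: the diene–allyl bond (Stille coupling), the trisubstituted C=C (Horner–Wadsworth–Emmons olefination) and the CH2–CH bond next to phosphorus (alkylation).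
- Forward: the ring A/ring B decalin comes ready-made from (+)-sclareolide and is opened to the tetrasubstituted alkene. The chain is joined in the order phosphonoacetate, stannyl enal, bromoallyl sulfone. The furanone is the last ring to arise, from the allyl sulfone and CO2 in one flask, and desilylation ends the route.
- Stereochemistry: both stereocentres (4aS,8aS) are those of sclareolide and are never touched. The alkene geometries come from equilibrating hydrostannation, E-selective olefination and stereoretentive coupling.

Key step: step 12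

Remark: in the names below, Dec = (4aS,8aS)-2,5,5,8a-tetramethyl-3,4,4a,5,6,7,8,8a-octahydronaphthalen-1-yl, the trans-fused bicyclic unit taken unchanged from (+)-sclareolide.

**Route**

Step 1
Reactants: 1 (+)-sclareolide
Product: 2 methyl 2-(Dec)acetate
Conditions: conc. H2SO4, MeOH, rt then 50 °C
Reagents that add atoms: methanol, CO
Why: Acid-catalysed alkyl–oxygen cleavage of the tertiary lactone C–O bond (E1 through the ring cation) with Fischer esterification should, under equilibrating conditions, settle on the tetrasubstituted ring alkene as the most stable isomer, while the two ring-fusion stereocentres are untouched and the two lactone-bearing stereocentres are deliberately erased.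

Step 2
Reactants: 2 methyl 2-(Dec)acetate
Product: 3 2-(Dec)ethanol
Conditions: LiAlH4, THF, 0 °C to rt
Reagents that add atoms: none
Why: Hydride reduction of an ester to the primary alcohol (LiAlH4 reduction), which leaves the isolated tetrasubstituted alkene alone.

Step 3
Reactants: 3 2-(Dec)ethanol
Product: 4 2-(Dec)ethyl iodide (Dec–CH2CH2–I)
Conditions: I2, PPh3, imidazole, CH2Cl2, 0 °C to rt
Reagents that add atoms: iodine, II
Why: Appel-type iodination of a primary alcohol through the alkoxyphosphonium salt and SN2 displacement, mild and non-acidic enough for the alkene.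

Step 4
Reactants: 4 2-(Dec)ethyl iodide; 5 triethyl phosphonoacetate
Product: 7 ethyl 2-(diethoxyphosphoryl)-4-(Dec)butanoate (both epimers at C2), via sodium phosphonoacetate 6 (not isolated)
Conditions: 5, NaH, THF, 0 °C; then 4, DMSO, 50 °C
Reagents that add atoms: none
Why: C-alkylation of the soft, weakly basic phosphonoacetate carbanion with a primary iodide (SN2), where the low basicity of the stabilised anion disfavours E2 elimination towards the conjugated diene.

Step 5
Reactants: 8 prop-2-yn-1-ol (propargyl alcohol)
Product: 9 (E)-3-(tributylstannyl)prop-2-en-1-ol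
Conditions: Bu3SnH, AIBN (cat.), neat, 80 °C
Reagents that add atoms: tributyltin hydride, CCCC[SnH](CCCC)CCCC
Why: Radical-chain hydrostannation of the terminal alkyne puts tin on the terminal carbon, and reversible stannyl-radical addition equilibrates the alkene towards the E isomer, which is separated from minor isomers by chromatography.

Step 6
Reactants: 9 (E)-3-(tributylstannyl)prop-2-en-1-ol
Product: 10 (E)-3-(tributylstannyl)prop-2-enal
Conditions: MnO2, CH2Cl2, rt
Reagents that add atoms: none
Why: Selective heterogeneous oxidation of an allylic alcohol to the enal by MnO2, which touches neither the vinyl–tin bond nor the alkene geometry.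

Step 7
Reactants: 7 ethyl 2-(diethoxyphosphoryl)-4-(Dec)butanoate; 10 (E)-3-(tributylstannyl)prop-2-enal
Product: 12 ethyl (2E,4E)-2-[2-(Dec)ethyl]-5-(tributylstannyl)penta-2,4-dienoate, via sodium phosphonate 11 (not isolated)
Conditions: 7, NaH, THF, 0 °C; then 10, 0 °C to rt
Reagents that add atoms: none
Why: Horner–Wadsworth–Emmons olefination of an α-branched phosphonoacetate with a conjugated aldehyde, in which reversible addition of the stabilised anion should favour the E-configured trisubstituted alkene (ester trans to the dienyl chain), the 4E geometry being carried over unchanged from 10.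

Step 8
Reactants: 12 ethyl (2E,4E)-2-[2-(Dec)ethyl]-5-(tributylstannyl)penta-2,4-dienoate
Product: 13 (2E,4E)-2-[2-(Dec)ethyl]-5-(tributylstannyl)penta-2,4-dien-1-ol
Conditions: i-Bu2AlH, CH2Cl2, −78 °C; Rochelle salt work-up
Reagents that add atoms: none
Why: Reduction of the conjugated ester to the allylic alcohol by 1,2-hydride delivery from i-Bu2AlH, which keeps both alkene geometries and the vinylstannane.

Step 9
Reactants: 13 (2E,4E)-2-[2-(Dec)ethyl]-5-(tributylstannyl)penta-2,4-dien-1-ol
Product: 14 tributyl[(1E,3E)-4-(tert-butyldimethylsilyloxymethyl)-6-(Dec)hexa-1,3-dienyl]stannane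
Conditions: TBSCl, imidazole, DMF, rt
Reagents that add atoms: tert-butyldimethylsilyl chloride, CC(C)(C)[Si](C)(C)Cl
Why: Imidazole-promoted silylation of the primary alcohol masks the O–H before the strongly basic key step.

Step 10
Reactants: 15 2,3-dibromopropene
Product: 16 2-bromoallyl phenyl sulfone, (2-bromoprop-2-enylsulfonyl)benzene
Conditions: PhSO2Na, DMF, rt
Reagents that add atoms: sodium benzenesulfinate, [Na+].[O-]S(=O)c1ccccc1
Why: SN2 S-alkylation of the sulfinate at the allylic bromide gives the sulfone, the vinylic bromide being inert to substitution.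

Step 11
Reactants: 14 tributyl[(1E,3E)-4-(tert-butyldimethylsilyloxymethyl)-6-(Dec)hexa-1,3-dienyl]stannane; 16 2-bromoallyl phenyl sulfone
Product: 17 {2-[(1E,3E)-4-(tert-butyldimethylsilyloxymethyl)-6-(Dec)hexa-1,3-dienyl]prop-2-enylsulfonyl}benzene
Conditions: Pd2(dba)3, AsPh3, CuI (cat.), NMP, rt
Reagents that add atoms: none
Why: Stille coupling, in which zerovalent palladium should insert into the vinylic C–Br bond faster than into the primary allylic C–S bond, the neutral base-free conditions keep the allyl sulfone from isomerising to the vinyl sulfone, and both alkene geometries are retained.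

Step 12
Reactants: 17 {2-[(1E,3E)-4-(tert-butyldimethylsilyloxymethyl)-6-(Dec)hexa-1,3-dienyl]prop-2-enylsulfonyl}benzene
Product: 20 4-[(1E,3E)-4-(tert-butyldimethylsilyloxymethyl)-6-(Dec)hexa-1,3-dienyl]furan-2(5H)-one, via lithiated sulfone 18 (not isolated), via lithium sulfonylcarboxylate 19 (not isolated)
Conditions: LiN(SiMe3)2 (1.05 equiv), THF, −78 °C; CO2 (1 atm), −78 to 0 °C; then Pd(PPh3)4 (5 mol %), 45 °C under CO2
Reagents that add atoms: carbon dioxide, O=C=O
Why: Proposed new method: the sulfonyl group acidifies the allylic CH2 so that LiN(SiMe3)2 gives allyl anion 18, which adds through its α-carbon to CO2 (new C–C bond, 19); zerovalent palladium then ionises the allylic C–S bond of 19 with loss of sulfinate to an η3-allylpalladium carrying the carboxylate on one terminus, and the carboxylate oxygen attacks the other, unsubstituted CH2 terminus (new C–O bond), leaving the C=C in the ring conjugated to the carbonyl. The closest known reaction types are α-functionalisation of allyl sulfones followed by palladium-catalysed substitution of the sulfonyl group (allyl sulfone as a 1,3-dipole equivalent), the palladium-catalysed coupling–cyclisation of 2,3-allenoic acids to butenolides, which passes through the same 1-carboxy-η3-allyl stage, and the palladium-catalysed [3+2] addition of trimethylenemethane complexes to CO2. The furanone ring closes by intramolecular O-allylation in which both reacting carbons belong to the allyl unit, a net [3+2] annulation of a three-carbon dipole with one C=O of CO2 (formally a five-membered SN2′ lactonisation, made possible by the metal-bound allyl). No stereocentre is formed: the carbon bearing sulfonyl and carboxylate is stereogenic only in 19 and ends as the ring CH=. The step needs α- and not γ-carboxylation, which charge localisation next to sulfur should secure, and ionisation of the sulfone only, which holds because the silyl ether is no leaving group; the carboxylate-bearing terminus cannot be attacked, and syn/anti exchange of the allyl complex brings the carboxylate within reach of the CH2 terminus. Because the dienyl chain sits on the central allyl carbon, it is cross-conjugated to both the anion and the allyl cation and should stay a spectator.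

Step 13
Reactants: 20 4-[(1E,3E)-4-(tert-butyldimethylsilyloxymethyl)-6-(Dec)hexa-1,3-dienyl]furan-2(5H)-one
Product: 21 4-[(1E,3E)-4-(hydroxymethyl)-6-(Dec)hexa-1,3-dienyl]furan-2(5H)-one (target)
Conditions: HF·pyridine, pyridine, THF, 0 °C to rt
Reagents that add atoms: none
Why: Fluoride-driven cleavage of the Si–O bond under buffered conditions frees the primary allylic alcohol without base that could open or isomerise the butenolide.

**Compound list**

1 | (+)-sclareolide, (3aR,5aS,9aS,9bR)-3a,6,6,9a-tetramethyldecahydronaphtho[2,1-b]furan-2(1H)-one | CC1(C)CCC[C@@]2(C)[C@H]1CC[C@@]1(C)OC(=O)C[C@@H]12 | starting material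
2 | methyl 2-(Dec)acetate | CC1=C(CC(=O)OC)[C@@]2(C)CCCC(C)(C)[C@@H]2CC1 | intermediate
3 | 2-(Dec)ethanol | CC1=C(CCO)[C@@]2(C)CCCC(C)(C)[C@@H]2CC1 | intermediate
4 | 2-(Dec)ethyl iodide | CC1=C(CCI)[C@@]2(C)CCCC(C)(C)[C@@H]2CC1 | intermediate
5 | triethyl phosphonoacetate | CCOC(=O)CP(=O)(OCC)OCC | starting material
6 | sodium salt of triethyl phosphonoacetate (not isolated) | [Na+].CCOC(=O)[CH-]P(=O)(OCC)OCC | intermediate
7 | ethyl 2-(diethoxyphosphoryl)-4-(Dec)butanoate, both epimers at C2 | CC1=C(CCC(C(=O)OCC)P(=O)(OCC)OCC)[C@@]2(C)CCCC(C)(C)[C@@H]2CC1 | intermediate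
8 | prop-2-yn-1-ol | C#CCO | starting material
9 | (E)-3-(tributylstannyl)prop-2-en-1-ol | CCCC[Sn](CCCC)(CCCC)/C=C/CO | intermediate
10 | (E)-3-(tributylstannyl)prop-2-enal | CCCC[Sn](CCCC)(CCCC)/C=C/C=O | intermediate
11 | sodium salt of phosphonate 7 (not isolated) | [Na+].CC1=C(CC[C-](C(=O)OCC)P(=O)(OCC)OCC)[C@@]2(C)CCCC(C)(C)[C@@H]2CC1 | intermediate
12 | ethyl (2E,4E)-2-[2-(Dec)ethyl]-5-(tributylstannyl)penta-2,4-dienoate | CC1=C(CC/C(C(=O)OCC)=C\C=C\[Sn](CCCC)(CCCC)CCCC)[C@@]2(C)CCCC(C)(C)[C@@H]2CC1 | intermediate
13 | (2E,4E)-2-[2-(Dec)ethyl]-5-(tributylstannyl)penta-2,4-dien-1-ol | CC1=C(CC/C(CO)=C\C=C\[Sn](CCCC)(CCCC)CCCC)[C@@]2(C)CCCC(C)(C)[C@@H]2CC1 | intermediate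
14 | tributyl[(1E,3E)-4-(tert-butyldimethylsilyloxymethyl)-6-(Dec)hexa-1,3-dienyl]stannane | CC1=C(CC/C(CO[Si](C)(C)C(C)(C)C)=C\C=C\[Sn](CCCC)(CCCC)CCCC)[C@@]2(C)CCCC(C)(C)[C@@H]2CC1 | intermediate
15 | 2,3-dibromopropene | C=C(Br)CBr | starting material
16 | 2-bromoallyl phenyl sulfone, (2-bromoprop-2-enylsulfonyl)benzene | C=C(Br)CS(=O)(=O)c1ccccc1 | intermediate
17 | {2-[(1E,3E)-4-(tert-butyldimethylsilyloxymethyl)-6-(Dec)hexa-1,3-dienyl]prop-2-enylsulfonyl}benzene | CC1=C(CC/C(CO[Si](C)(C)C(C)(C)C)=C\C=C\C(=C)CS(=O)(=O)c2ccccc2)[C@@]3(C)CCCC(C)(C)[C@@H]3CC1 | intermediate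
18 | α-lithiated sulfone of 17 (not isolated) | [Li+].CC1=C(CC/C(CO[Si](C)(C)C(C)(C)C)=C\C=C\C(=C)[CH-]S(=O)(=O)c2ccccc2)[C@@]3(C)CCCC(C)(C)[C@@H]3CC1 | intermediate
19 | lithium 2-(phenylsulfonyl)-3-methylidene carboxylate from 18 and CO2, both epimers at the sulfonyl carbon (not isolated) | [Li+].CC1=C(CC/C(CO[Si](C)(C)C(C)(C)C)=C\C=C\C(=C)C(C(=O)[O-])S(=O)(=O)c2ccccc2)[C@@]3(C)CCCC(C)(C)[C@@H]3CC1 | intermediate
20 | 4-[(1E,3E)-4-(tert-butyldimethylsilyloxymethyl)-6-(Dec)hexa-1,3-dienyl]furan-2(5H)-one | CC1=C(CC/C(CO[Si](C)(C)C(C)(C)C)=C\C=C\C2=CC(=O)OC2)[C@@]3(C)CCCC(C)(C)[C@@H]3CC1 | intermediate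
21 | 4-[(1E,3E)-4-(hydroxymethyl)-6-(Dec)hexa-1,3-dienyl]furan-2(5H)-one | CC1=C(CC/C(=C\C=C\C2=CC(=O)OC2)CO)[C@@]2(C)CCCC(C)(C)[C@@H]2CC1 | target

**Step count**

Total: 13 steps. Longest linear sequence: 10 steps (1, 2, 3, 4, 7, 8, 9, 11, 12, 13).

**Steps most likely to fail**

Step 12 (key step). What may go wrong:
- carboxylation at the γ-carbon instead of the α-carbon of the allyl anion;
- loss of CO2 from the α-sulfonyl carboxylate on warming before the sulfone ionises;
- sluggish ionisation of the electron-rich, carboxylate-bearing allyl sulfone;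
- base-mediated migration of the alkene into conjugation with the sulfone.

The fallback uses known chemistry and buys the lactone instead of building it. It sets out from 14: Stille coupling of 14 with commercial 4-bromofuran-2(5H)-one (Pd2(dba)3, AsPh3, CuI, NMP, rt) should give 20 directly. The route is rejoined at 20 for step 13, and no new compound is made on the way.

Step 11. What may go wrong:
- β-elimination of sulfinate from the 2-palladated allyl sulfone after oxidative addition;
- competing insertion of zerovalent palladium into the allylic C–S bond;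
- isomerisation of the allyl sulfone during coupling.

The fallback brings in the sulfonyl group only after the C–C bond is made. It sets out from 14: Stille coupling with commercial 2-bromoprop-2-en-1-ol under the same catalyst should give the trienol 2-[(1E,3E)-4-(tert-butyldimethylsilyloxymethyl)-6-(Dec)hexa-1,3-dienyl]prop-2-en-1-ol F1. Appel bromination (CBr4, PPh3, CH2Cl2, 0 °C) should give the allylic bromide 2-[(1E,3E)-4-(tert-butyldimethylsilyloxymethyl)-6-(Dec)hexa-1,3-dienyl]prop-2-enyl bromide F2. Displacement with PhSO2Na in DMF should give 17, where the route is rejoined; direct and allylically transposed substitution lead to the same sulfone because the two allyl termini are equivalent.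

Step 7. What may go wrong:
- poor E/Z control in forming the trisubstituted alkene;
- base-induced degradation of the stannyl enal.

The fallback replaces the phosphonate carbanion by a neutral α-branched stabilised phosphorane, which normally gives the E-enoate with high selectivity. It sets out from 4: C-alkylation of commercial ethyl (triphenylphosphoranylidene)acetate with 4 (MeCN, reflux) should give the phosphonium iodide [1-ethoxy-1-oxo-4-(Dec)butan-2-yl]triphenylphosphonium iodide F3. Deprotonation (aqueous NaOH, CH2Cl2) should give the ylide ethyl 4-(Dec)-2-(triphenylphosphoranylidene)butanoate F4. Wittig reaction of F4 with 10 in toluene at 80 °C should give 12, where the route is rejoined.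

Further compounds
F0 | step 12 | none | none
F1 | step 11 | 2-[(1E,3E)-4-(tert-butyldimethylsilyloxymethyl)-6-(Dec)hexa-1,3-dienyl]prop-2-en-1-ol | CC1=C(CC/C(CO[Si](C)(C)C(C)(C)C)=C\C=C\C(=C)CO)[C@@]2(C)CCCC(C)(C)[C@@H]2CC1
F2 | step 11 | 2-[(1E,3E)-4-(tert-butyldimethylsilyloxymethyl)-6-(Dec)hexa-1,3-dienyl]prop-2-enyl bromide | CC1=C(CC/C(CO[Si](C)(C)C(C)(C)C)=C\C=C\C(=C)CBr)[C@@]2(C)CCCC(C)(C)[C@@H]2CC1
F3 | step 7 | [1-ethoxy-1-oxo-4-(Dec)butan-2-yl]triphenylphosphonium iodide | [I-].CC1=C(CCC(C(=O)OCC)[P+](c2ccccc2)(c2ccccc2)c2ccccc2)[C@@]3(C)CCCC(C)(C)[C@@H]3CC1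
F4 | step 7 | ethyl 4-(Dec)-2-(triphenylphosphoranylidene)butanoate | CC1=C(CCC(C(=O)OCC)=P(c2ccccc2)(c2ccccc2)c2ccccc2)[C@@]3(C)CCCC(C)(C)[C@@H]3CC1
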